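At 40 min, twice the time of the last earlier reading, I want the excess of right-handed over left-handed substrate in west and in east, two flasks that differ in their solid reagent.

| flask | left-handed substrate | right-handed substrate | protic impurity | solid reagent | free catalyst | remark | time |
|---|---|---|---|---|---|---|---|
| Monday's | 31 mM | 31 mM | 0.62 mM | 20 mM | 31 µM | run made earlier |  |
| Sunday's | 31 mM | 31 mM | 0.62 mM | 61 mM | 31 µM | run made earlier |  |
| west | 31 mM | 31 mM | 0.620 mM | 24.8 mM | 31 µM |  | 40 min |
| east | 31 mM | 31 mM | 0.620 mM | 80.0 mM | 31 µM |  | 40 min |

| run | time / min | right-handed substrate / % | left-handed substrate / % |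
|---|---|---|---|
| Monday's | 1.50 | 49.9 | 49.2 |
| Monday's | 2.50 | 49.8 | 49.1 |
| Monday's | 4.00 | 49.2 | 47.9 |
| Monday's | 6.00 | 49.1 | 45.5 |
| Monday's | 8.00 | 49.9 | 43.3 |
| Monday's | 12.0 | 48.7 | 40.6 |
| Monday's | 20.0 | 47.4 | 33.4 |
| Sunday's | 1.50 | 49.7 | 50.4 |
| Sunday's | 2.50 | 49.3 | 49.0 |
| Sunday's | 4.00 | 50.3 | 48.0 |
| Sunday's | 6.00 | 49.6 | 45.6 |
| Sunday's | 8.00 | 48.9 | 44.2 |
| Sunday's | 12.0 | 49.2 | 40.2 |
| Sunday's | 20.0 | 46.9 | 32.8 |

(standard deviation of a reading: 0.5 percentage points)

- the flask that ends with the higher excess of right-handed substrate over left-handed substrate among what is left of the two, or "neither" when 2 percentage points or less lies between them (west / east / neither)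
- excess of right-handed substrate over left-handed substrate among what is left of the two at the end, west
- excess of right-handed substrate over left-handed substrate among what is left of the two at the end, east

- free catalyst is single-handed; left-handed substrate and right-handed substrate are mirror images of each other, charged as a racemate, each of them at the stated concentration
- given per volume of solution although it is solid: solid reagent
- at the start none of the solid reagent is in solution
- an excess is the difference of the two amounts in percent of their sum
- an excess is below zero if the other one leads

I draw the mean of both runs, in parts of each substrate's own charge. Left-handed substrate starts flat, at 99.6% after 1.50 min, then bends down to 91.1% at 6.00 min and 66.2% at 20.0 min, while right-handed substrate stands at 94.3%. The ratio of the logarithms of these two rests, read off scattered readings, is my selectivity factor, 7.03, and I take the rest of right-handed substrate as the rest of left-handed raised to one over that factor.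

Beyond 20.0 min the readings leave the bend open. A straight line leaves 30.6% of left-handed substrate at 40 min and an exponential 42.0%, so I take their mean, 36.3%. Right-handed substrate then keeps 86.6%, which by my count costs 23.9 mM of reagent, less than east holds, and I reckon east at 40.9%.

West holds 24.2 mM beyond the impurity, a margin of 0.300 mM, so I go round again. Within the scatter, Monday's run kept the pace of Sunday's up to 20.0 min, with 7.13 mM of reagent left by my count. I let west keep pace down to that amount, a knee at 28.2 min, and then let the pace fall in proportion to the reagent left, which in this reckoning comes to 2.72 mM at the end. The two rests then add up to 131% of one charge. Putting east's right-handed rest in and each answer back twice gives 88.3% for right-handed substrate and 35.0% for west, so I expect east higher.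

The forecast says east, with 41% for west and 45% for east, reasoning that “the rate doesn't depend on solid loading while solid remains”.

The flask gives east, with 33.0% in west and 39.4% in east.

    free catalyst + right-handed substrate ⇌ catalyst intermediate B (K = 71.0 M⁻¹, k = 28000 M⁻¹ min⁻¹)
    left-handed product ⇌ right-handed product (k = 0.150 min⁻¹)
    solid reagent ⇌ coupling partner, rate k3*(cs3 - [coupling partner]) while solid is left; crystals form when [coupling partner] > cs3 (solubility = 10.0 mM, k = 0.520 min⁻¹)
    coupling partner + catalyst intermediate B → free catalyst + right-handed product (k = 1200 M⁻¹ min⁻¹)
    coupling partner + catalyst intermediate A → free catalyst + left-handed product (k = 3900 M⁻¹ min⁻¹)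
    coupling partner + protic impurity → quenched reagent (k = 420 M⁻¹ min⁻¹)
    free catalyst + left-handed substrate ⇌ catalyst intermediate A (K = 140 M⁻¹, k = 6.00 × 10⁵ M⁻¹ min⁻¹)

West ends with 45% of its left-handed substrate, so the factor gives 89.1% of right-handed substrate and an excess of 33.4%; west holds 88% of its right-handed substrate, with an excess of 33.0%. The neighbouring flask is west read at 15 min. It keeps 75% of its left-handed substrate, so the factor gives 96.1% of right-handed substrate and an excess of 12.0%, and that flask holds 96% with an excess of 11.9%.

The runs are simulated for an exercise; the scatter is artificial.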